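**Retrosynthetic overview**
- The C2–C1′ bond is cut last: target ⇒ C2 lactol of the pyran-fused syncarpic unit + syncarpic acid (acid-mediated C-alkylation; C2 under thermodynamic control).
- Lactol ⇒ enol δ-lactone (half-reduction).
- Enol δ-lactone ⇒ α-isopropyl-α-diazoketone by a photochemical Wolff 1,2-shift that forms C3–C4 with retention; the ketene is captured by the enol oxygen, closing the dihydropyran ring.
- Diazoketone ⇒ syncarpic acid + (R)-α-bromo-α′-diazoketone (SN2, inversion, sets C4) ⇐ (R)-2-bromo-4-methylpentanoic acid (from D-leucine) + 1-diazo-2-methylpropane.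
- Ring order: both carbocycles are bought as syncarpic acid; the pyran ring forms in the photochemical step; the second syncarpyl unit is attached last.

Assumption: syncarpic acid and (R)-2-bromo-4-methylpentanoic acid (D-leucine, NaNO2/HBr, retention) are purchased, and the 2,3-cis/3,4-trans arrangement of the target is taken to be the thermodynamic one relative to C4 (C4-isobutyl pseudoaxial, C3-isopropyl anti to it, C2-substituent equatorial).

**Step 1**
Reactants: 1 isobutyraldehyde; 2 hydrazine hydrate
Product: 3 (2-methylpropylidene)hydrazine (isobutyraldehyde hydrazone)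
Conditions: N2H4·H2O (5 equiv), EtOH, 0 °C → rt; extract, use crude
Reagents that add atoms: none beyond reactant 2 (hydrazine, NN)
Why: Hydrazone condensation; the large excess of hydrazine suppresses azine formation.

**Step 2**
Reactants: 3
Product: 4 1-diazo-2-methylpropane (cold Et2O solution, not isolated)
Conditions: activated MnO2, Na2SO4, Et2O, −20 °C; filter cold, use at once
Reagents that add atoms: none
Why: Dehydrogenation of an N-unsubstituted hydrazone to a non-stabilised diazoalkane (hydrazone oxidation).

**Step 3**
Reactants: 5 (R)-2-bromo-4-methylpentanoic acid; 4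
Product: 6 (5R)-5-bromo-3-diazo-2,7-dimethyloctan-4-one
Conditions: i-BuOCOCl, N-methylmorpholine, THF, −20 °C; then 4 (2.5 equiv), Et2O, −20 → 0 °C
Reagents that add atoms: none beyond reactant 4
Why: Arndt–Eistert-type acylation of a diazoalkane by a mixed anhydride; the bromide-bearing stereocentre is not touched and stays R.

**Step 4**
Reactants: 6; 7 syncarpic acid (2,2,4,4-tetramethylcyclohexane-1,3,5-trione)
Product: 8 3-hydroxy-4,4,6,6-tetramethyl-2-[(5R)-3-diazo-2,7-dimethyl-4-oxooctan-5-yl]cyclohex-2-ene-1,5-dione (formed as its caesium enolate, carried forward as the filtered solution)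
Conditions: 7 (1.2 equiv), Cs2CO3 (1.5 equiv), MeCN, 0 °C → rt, dark; filter
Reagents that add atoms: none beyond reactant 7
Why: SN2 C-alkylation of the soft β-triketone enolate by an α-bromo ketone (interrupted Feist–Benary type) with inversion, which fixes C4 from the bought stereocentre (the descriptor stays R only because the CIP ranking changes).

**Step 5 (photochemical key step)**
Reactants: 8
Product: 9 (3S,4S)-6,6,8,8-tetramethyl-4-(2-methylpropyl)-3-(propan-2-yl)-3,4,6,8-tetrahydro-2H-chromene-2,5,7-trione (enol δ-lactone, 3,4-trans)
Conditions: hν (405 nm LEDs), MeCN (0.02 M), 0 °C, N2; AcOH quench; then DBU (0.1 equiv), CH2Cl2, rt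
Reagents that add atoms: none
Why: Proposed new method: direct n→π* excitation of the fully substituted α-diazoketone expels N2 while the C4 stereocentre migrates from the acyl carbon to the diazo carbon with retention (Wolff 1,2-shift, forming C3–C4; descriptor becomes S by ranking only), and the resulting alkyl(isopropyl)ketene is captured 6-exo by the tethered triketone enolate oxygen to close the pyranone, after which protonation and DBU equilibration give the trans (3S) lactone under control of C4; the closest known chemistry is Arndt–Eistert homologation with higher diazoalkanes and photo-Wolff with intramolecular phenol or alcohol capture, neither shown for a tetrasubstituted diazoketone whose migrating carbon carries a β-triketone enolate, nor with enolate-oxygen termination.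

**Step 6**
Reactants: 9
Product: 10 (3S,4S)-2-hydroxy-6,6,8,8-tetramethyl-4-(2-methylpropyl)-3-(propan-2-yl)-2,3,4,8-tetrahydro-chromene-5,7(6H)-dione (lactol, C2 anomeric mixture)
Conditions: DIBAL-H (1.05 equiv), CH2Cl2, −78 °C; Rochelle salt work-up
Reagents that add atoms: none
Why: Partial reduction of the most electrophilic carbonyl (the enol ester) to the lactol; the hindered C7 ketone and the vinylogous C5 carbonyl are left, and C3/C4 are untouched.

**Step 7**
Reactants: 10; 7 syncarpic acid
Product: 11 ericifolione, (2R,3S,4S)-2-(2-hydroxy-3,3,5,5-tetramethyl-4,6-dioxocyclohex-1-en-1-yl)-4-isobutyl-3-isopropyl-6,6,8,8-tetramethyl-3,4-dihydro-2H-chromene-5,7(6H,8H)-dione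
Conditions: 7 (1.2 equiv), TsOH·H2O (10 mol %), 4 Å MS, CH2Cl2, 0 °C → rt
Reagents that add atoms: none beyond reactant 7
Why: Acid-mediated Knoevenagel-type C-alkylation of syncarpic acid by the lactol (oxocarbenium, or alkylidene then oxa-Michael closure); C2 equilibrates through reversible oxa-Michael ring opening to the equatorial 2R isomer (cis to C3-iPr, trans to C4-iBu), and the amine-free acidic conditions avoid enamine-driven retro-Michael loss of C4.

**Compound list**
1 | isobutyraldehyde | CC(C)C=O | starting material
2 | hydrazine hydrate | NN.O | starting material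
3 | (2-methylpropylidene)hydrazine | CC(C)C=NN | intermediate
4 | 1-diazo-2-methylpropane | CC(C)C=[N+]=[N-] | intermediate
5 | (R)-2-bromo-4-methylpentanoic acid | CC(C)C[C@@H](Br)C(=O)O | starting material
6 | (5R)-5-bromo-3-diazo-2,7-dimethyloctan-4-one | CC(C)C[C@@H](Br)C(=O)C(=[N+]=[N-])C(C)C | intermediate
7 | syncarpic acid | CC1(C)C(=O)CC(=O)C(C)(C)C1=O | starting material
8 | syncarpyl α-diazoketone (R at the chain stereocentre) | CC(C)C[C@H](C1=C(O)C(C)(C)C(=O)C(C)(C)C1=O)C(=O)C(=[N+]=[N-])C(C)C | intermediate
9 | (3S,4S) enol δ-lactone | CC(C)C[C@@H]1C2=C(OC(=O)[C@H]1C(C)C)C(C)(C)C(=O)C(C)(C)C2=O | intermediate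
10 | (3S,4S) lactol | CC(C)C[C@@H]1C2=C(OC(O)[C@H]1C(C)C)C(C)(C)C(=O)C(C)(C)C2=O | intermediate
11 | ericifolione (2R,3S,4S) | CC(C)C[C@@H]1C2=C(O[C@@H](C3=C(O)C(C)(C)C(=O)C(C)(C)C3=O)[C@H]1C(C)C)C(C)(C)C(=O)C(C)(C)C2=O | target

**Step count**
Total steps: 7. Longest linear sequence: 7 (1 → 3 → 4 → 6 → 8 → 9 → 10 → 11); 5 steps from the chiral starting material 5. Intermediates 4 and 8 are used without isolation.

**Three steps most likely to fail**
1. Step 5 (proposed new method). A carbene 1,2-H shift from the isopropyl methine (giving an enone) or O-capture of the carbene may compete with the Wolff shift. Fallback (known chemistry): make the unsubstituted diazoketone from 5 with TMSCHN2, alkylate as in Step 4, and run a standard photochemical Arndt–Eistert/Wolff lactonisation to the C3-unsubstituted enol lactone. Then install the isopropyl group after ring formation by lactone enolate aldol with acetone, dehydration, hydrogenation and DBU equilibration to trans.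
2. Step 4. O-alkylation of the triketone enolate, or erosion of ee by bromide exchange on the α-bromo ketone, may occur. Fallback: reverse the order and change the electrophile class. C-alkylate syncarpic acid with methyl (R)-2-(trifluoromethanesulfonyloxy)-4-methylpentanoate (non-nucleophilic leaving group, ester instead of ketone), then saponify, mask the enol as its methyl ether and build the diazoketone on the alkylated acid.
3. Step 6. The enol lactone may over-reduce, or the ring ketones may be attacked. Fallback: skip the lactol. Transfer the acyl group of 9 to carbon of syncarpic acid (Et3N, cat. DMAP, O→C acyl shift) to give the 2-acyl syncarpic acid, then reduce that ketone with NaBH4; the carbinol dehydrates to the alkylidene, which closes to 11 by oxa-Michael addition.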